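Ring A, a fully substituted benzene with para oxygens at C5 and C8 flanking the vicinal C6/C7 methoxy groups, is disconnected at C8–C8a and C4a–C5 to dimethyl squarate and a 3-metallated 6-aryl-4-pyranone that already contains ring C and the benzyl-protected ring B. The precursor of the key step is the resulting 4-hydroxy-2,3-dimethoxy-4-(pyranon-3-yl)cyclobutenone. On heating it opens to a dienylketene whose 6π closure onto the pyranone O–CH= carbon forms C8–C8a, closes ring A and delivers the 5,8-hydroquinone in one operation, with O5 chelated to the C4 carbonyl and O8 free for selective methylation.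

Key step: step 6

Remarks on the chemistry
- The target has no stereocentre. The only stereocentres on the route (the carbinol carbon of 12 and C8a of 14) form as racemates and are erased in step 6, so no enantiocontrol is needed.
- Atom mapping of the key step was checked and is consistent: cyclobutenone C1 (C=O) → C8, C2 → C7, C3 → C6, C4 (carbinol) → C5; pyranone C3 → C4a, pyranone C2 → C8a.
- Design choice: iodine is installed on the enone before the pyranone ring is built. Electrophilic iodination of the finished 2-aryl-4-pyranone could attack either α-carbon or the dialkoxyarene; ring construction from the iodo-enone fixes the site.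
- Numbering: 9 is named with aryl at C2 and iodine at C5; in 12 the same ring is numbered from the other side (aryl C6, cyclobutenyl C3, O–CH= C2).

Step 1
Reactants: 1 2,5-dihydroxybenzoic acid
Product: 3 2,5-bis(benzyloxy)benzoic acid, via tribenzyl ester 2 (not isolated)
Conditions: BnBr (3.3 equiv), K2CO3, DMF, 60 °C; aqueous work-up, crude ester in THF/MeOH, 2 M NaOH, 60 °C; then HCl to pH 2
Reagents that add atoms: benzyl bromide BrCc1ccccc1; sodium hydroxide [Na+].[OH-]
Why: Williamson O-benzylation of both phenols and the carboxylate, then saponification of the benzyl ester (acyl–oxygen cleavage), should give the acid because aryl benzyl ethers are inert to hydroxide.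

Step 2
Reactants: 3 2,5-bis(benzyloxy)benzoic acid
Product: 4 2,5-bis(benzyloxy)benzoyl chloride
Conditions: (COCl)2, cat. DMF, CH2Cl2, 0 °C → rt; evaporate, use crude
Reagents that add atoms: oxalyl chloride ClC(=O)C(Cl)=O
Why: Acid chloride formation through the Vilsmeier-type chloroiminium catalyst is mild enough to leave the benzyl ethers untouched.

Step 3
Reactants: 5 (E)-4-methoxybut-3-en-2-one
Product: 6 (Z)-3-iodo-4-methoxybut-3-en-2-one
Conditions: I2 (1.3 equiv), pyridine/CH2Cl2 1:1, 0 °C → rt, dark; aq. Na2S2O3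
Reagents that add atoms: iodine II
Why: Johnson-type α-iodination of an enone (iodine/pyridine), a reaction established for β-alkoxy enones with a β-hydrogen, should put iodine on C3 because this is the nucleophilic enol-ether carbon.

Step 4
Reactants: 6 (Z)-3-iodo-4-methoxybut-3-en-2-one; 4 2,5-bis(benzyloxy)benzoyl chloride
Product: 9 2-[2,5-bis(benzyloxy)phenyl]-5-iodo-4H-pyran-4-one, via lithium enolate 7 (not isolated), via iodo diketone 8 (not isolated)
Conditions: 6 (2.2 equiv), LiHMDS (2.2 equiv), THF, −78 °C; 4 (1.0 equiv), −78 → −30 °C; aq. NH4Cl; crude in PhMe, TFA (0.5 equiv), rt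
Reagents that add atoms: none
Why: Claisen-type C-acylation of the kinetic methyl-ketone enolate, then acid-catalysed 6-endo addition of the diketone enol oxygen to the β-methoxy enone with loss of methanol (cyclocondensation to a 4-pyranone), should place iodine unambiguously next to the unsubstituted O–CH= carbon.

Step 5
Reactants: 9 2-[2,5-bis(benzyloxy)phenyl]-5-iodo-4H-pyran-4-one; 10 dimethyl squarate
Product: 12 rac-4-{6-[2,5-bis(benzyloxy)phenyl]-4-oxo-4H-pyran-3-yl}-4-hydroxy-2,3-dimethoxycyclobut-2-en-1-one, via pyranonylmagnesium chloride 11 (not isolated)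
Conditions: iPrMgCl·LiCl (1.1 equiv), THF, −78 °C, 20 min; 10 (1.5 equiv) in THF, −78 → −40 °C; sat. aq. NH4Cl at −40 °C; no acid, deactivated silica
Reagents that add atoms: none
Why: Iodine–magnesium exchange on an α-iodo vinylogous ester is fast at −78 °C, and the alkenyl Grignard should add 1,2 to one of the two equivalent squarate carbonyls (Grignard addition), giving the carbinol centre as a racemate that step 6 erases.

Step 6
Reactants: 12 rac-4-{6-[2,5-bis(benzyloxy)phenyl]-4-oxo-4H-pyran-3-yl}-4-hydroxy-2,3-dimethoxycyclobut-2-en-1-one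
Product: 15 2-[2,5-bis(benzyloxy)phenyl]-5,8-dihydroxy-6,7-dimethoxy-4H-chromen-4-one, via dienylketene 13 (not isolated), via bicyclic dienone 14 (not isolated)
Conditions: PhMe (degassed, 0.02 M), 110 °C, Ar; p-xylene, 138 °C if conversion is slow
Reagents that add atoms: none
Why: Thermal conrotatory 4π opening of the cyclobutenone C1–C4 bond, with the C4 hydroxyl turning outward (donor torquoselectivity), should give the (Z)-dienylketene 13 with the pyranone cis to the ketene. A 6π electrocyclisation of the all-carbon triene (ketene C=C, C(OMe)=C(OH), pyranone C3=C2) joins the ketene carbon to pyranone C2, which is C8 to C8a, closing the six-membered ring A as dienone 14; enolisation with loss of the 8a-hydrogen then gives the hydroquinone. The closest known reaction type is the Moore ring expansion of 4-hydroxy-4-alkenyl, aryl or heteroaryl cyclobutenones to hydroquinones. No stereocentre is formed in the product, since the carbinol centre of 12 and the transient C8a centre of 14 both become sp2. Regiochemistry is inherent because only pyranone C2 lies 1,6 to the ketene carbon, and the outward hydroxyl cannot reach the ketene to lactonise. Exclusion of oxygen is needed so that the hydroquinone is not oxidised to the 5,8-quinone.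

Step 7
Reactants: 15 2-[2,5-bis(benzyloxy)phenyl]-5,8-dihydroxy-6,7-dimethoxy-4H-chromen-4-one
Product: 16 2-[2,5-bis(benzyloxy)phenyl]-5-hydroxy-6,7,8-trimethoxy-4H-chromen-4-one
Conditions: MeI (1.15 equiv), K2CO3 (1.5 equiv), acetone (degassed), 40 °C, Ar
Reagents that add atoms: iodomethane CI
Why: Williamson methylation with limited methyl iodide should take only the 8-hydroxyl, because the 5-hydroxyl is hydrogen-bonded to the C4 carbonyl and is much less nucleophilic, as in classical partial methylation of 5-hydroxyflavones.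

Step 8
Reactants: 16 2-[2,5-bis(benzyloxy)phenyl]-5-hydroxy-6,7,8-trimethoxy-4H-chromen-4-one
Product: 17 5,2',5'-trihydroxy-6,7,8-trimethoxyflavone
Conditions: H2 (1 atm), 10% Pd/C, EtOAc/MeOH, rt; filter and concentrate under Ar
Reagents that add atoms: none
Why: Catalytic hydrogenolysis of the two aryl benzyl ethers under neutral conditions should leave the flavone C2=C3 bond and the methyl ethers intact.

Compound list
1 | 2,5-dihydroxybenzoic acid | O=C(O)c1cc(O)ccc1O | starting material
2 | benzyl 2,5-bis(benzyloxy)benzoate | O=C(OCc1ccccc1)c1cc(OCc2ccccc2)ccc1OCc1ccccc1 | intermediate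
3 | 2,5-bis(benzyloxy)benzoic acid | O=C(O)c1cc(OCc2ccccc2)ccc1OCc1ccccc1 | intermediate
4 | 2,5-bis(benzyloxy)benzoyl chloride | O=C(Cl)c1cc(OCc2ccccc2)ccc1OCc1ccccc1 | intermediate
5 | (E)-4-methoxybut-3-en-2-one | CO/C=C/C(C)=O | starting material
6 | (Z)-3-iodo-4-methoxybut-3-en-2-one | CO/C=C(\I)C(C)=O | intermediate
7 | lithium enolate of 6 (lithium (Z)-3-iodo-4-methoxybuta-1,3-dien-2-olate) | CO/C=C(\I)C(=C)O[Li] | intermediate
8 | (Z)-1-[2,5-bis(benzyloxy)phenyl]-4-iodo-5-methoxypent-4-ene-1,3-dione (drawn as the diketo form; largely enolised) | CO/C=C(\I)C(=O)CC(=O)c1cc(OCc2ccccc2)ccc1OCc1ccccc1 | intermediate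
9 | 2-[2,5-bis(benzyloxy)phenyl]-5-iodo-4H-pyran-4-one | O=c1cc(-c2cc(OCc3ccccc3)ccc2OCc2ccccc2)occ1I | intermediate
10 | dimethyl squarate (3,4-dimethoxycyclobut-3-ene-1,2-dione) | COC1=C(OC)C(=O)C1=O | starting material
11 | {6-[2,5-bis(benzyloxy)phenyl]-4-oxo-4H-pyran-3-yl}magnesium chloride | O=c1cc(-c2cc(OCc3ccccc3)ccc2OCc2ccccc2)occ1[Mg]Cl | intermediate
12 | rac-4-{6-[2,5-bis(benzyloxy)phenyl]-4-oxo-4H-pyran-3-yl}-4-hydroxy-2,3-dimethoxycyclobut-2-en-1-one | COC1=C(OC)C(O)(c2coc(-c3cc(OCc4ccccc4)ccc3OCc3ccccc3)cc2=O)C1=O | intermediate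
13 | (Z)-dienylketene: 4-{6-[2,5-bis(benzyloxy)phenyl]-4-oxo-4H-pyran-3-yl}-4-hydroxy-2,3-dimethoxybuta-1,3-dien-1-one, pyranone cis to the ketene | O=C=C(OC)/C(OC)=C(/O)c1coc(-c2cc(OCc3ccccc3)ccc2OCc2ccccc2)cc1=O | intermediate
14 | rac-2-[2,5-bis(benzyloxy)phenyl]-5-hydroxy-6,7-dimethoxy-8aH-chromene-4,8-dione (keto tautomer of 15) | COC1=C(OC)C(=O)C2OC(-c3cc(OCc4ccccc4)ccc3OCc3ccccc3)=CC(=O)C2=C1O | intermediate
15 | 2-[2,5-bis(benzyloxy)phenyl]-5,8-dihydroxy-6,7-dimethoxy-4H-chromen-4-one | COc1c(OC)c(O)c2c(=O)cc(-c3cc(OCc4ccccc4)ccc3OCc3ccccc3)oc2c1O | intermediate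
16 | 2-[2,5-bis(benzyloxy)phenyl]-5-hydroxy-6,7,8-trimethoxy-4H-chromen-4-one | COc1c(OC)c(O)c2c(=O)cc(-c3cc(OCc4ccccc4)ccc3OCc3ccccc3)oc2c1OC | intermediate
17 | 5,2',5'-trihydroxy-6,7,8-trimethoxyflavone (achiral) | COc1c(OC)c(O)c2c(=O)cc(-c3cc(O)ccc3O)oc2c1OC | target

Total step count: 8
Longest linear sequence: 7 steps (1 → 3 → 4 → 9 → 12 → 15 → 16 → 17; steps 1, 2, 4, 5, 6, 7, 8). Step 3 is the one-step side branch to 6.

Steps most likely to fail

Step 5. The 3-magnesiated pyranone may fragment by β-elimination across C2=C3 with loss of the ring oxygen, or the exchange reagent may add to the pyranone before exchange is complete. Fallback: starting from 9, oxidative insertion of zinc (activated Zn dust, LiCl, THF, rt) should give the non-basic, fragmentation-resistant {6-[2,5-bis(benzyloxy)phenyl]-4-oxo-4H-pyran-3-yl}zinc iodide F1. Its MgCl2-promoted 1,2-addition to the strongly electrophilic carbonyl of dimethyl squarate 10, followed by NH4Cl quench, returns to the route at 12.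

Step 6. Capture of the dienylketene by the hydroxyl or adventitious nucleophiles, or thermal decomposition of the pyranone, may outrun the 6π closure, and the hydroquinone may over-oxidise. Fallback (classical flavone construction, leaving the squarate route): starting from acid chloride 4, O-acylation of commercial 2'-hydroxy-3',4',5',6'-tetramethoxyacetophenone F2 in pyridine should give 2-acetyl-3,4,5,6-tetramethoxyphenyl 2,5-bis(benzyloxy)benzoate F3. Baker–Venkataraman rearrangement (KOH, pyridine, 50 °C) gives 1-[2,5-bis(benzyloxy)phenyl]-3-(2-hydroxy-3,4,5,6-tetramethoxyphenyl)propane-1,3-dione F4. Acid-catalysed cyclodehydration (cat. p-TsOH, PhMe, reflux) gives 2-[2,5-bis(benzyloxy)phenyl]-5,6,7,8-tetramethoxy-4H-chromen-4-one F5. Chelation-directed cleavage of the 5-O-methyl group alone (BCl3, 1.2 equiv, CH2Cl2, −78 → 0 °C) returns to the route at 16.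

Step 4. The α-iodo enolate may be acylated on oxygen or lose iodine, or acid may cause proto-deiodination during ring closure. Fallback: starting from 4 and 5, the same LiHMDS protocol on the iodine-free enone goes through the lithium enolate of 5, lithium (E)-4-methoxybuta-1,3-dien-2-olate F6, to (E)-1-[2,5-bis(benzyloxy)phenyl]-5-methoxypent-4-ene-1,3-dione F7. TFA closes this to 2-[2,5-bis(benzyloxy)phenyl]-4H-pyran-4-one F8. Iodination with I2/pyridine (addition–elimination that starts at the unsubstituted O–CH= carbon, so iodine should enter the adjacent C5) returns to the route at 9. Attack next to the aryl-bearing carbon or on the dialkoxyarene is the competing process here, which is why this order is the fallback and not the main route.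

Further compounds
F1 | step 5 | {6-[2,5-bis(benzyloxy)phenyl]-4-oxo-4H-pyran-3-yl}zinc iodide | O=c1cc(-c2cc(OCc3ccccc3)ccc2OCc2ccccc2)occ1[Zn]I
F2 | step 6 | 2'-hydroxy-3',4',5',6'-tetramethoxyacetophenone | CC(=O)c1c(O)c(OC)c(OC)c(OC)c1OC
F3 | step 6 | 2-acetyl-3,4,5,6-tetramethoxyphenyl 2,5-bis(benzyloxy)benzoate | CC(=O)c1c(OC(=O)c2cc(OCc3ccccc3)ccc2OCc2ccccc2)c(OC)c(OC)c(OC)c1OC
F4 | step 6 | 1-[2,5-bis(benzyloxy)phenyl]-3-(2-hydroxy-3,4,5,6-tetramethoxyphenyl)propane-1,3-dione | O=C(CC(=O)c1cc(OCc2ccccc2)ccc1OCc1ccccc1)c1c(O)c(OC)c(OC)c(OC)c1OC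
F5 | step 6 | 2-[2,5-bis(benzyloxy)phenyl]-5,6,7,8-tetramethoxy-4H-chromen-4-one | COc1c(OC)c(OC)c2c(=O)cc(-c3cc(OCc4ccccc4)ccc3OCc3ccccc3)oc2c1OC
F6 | step 4 | lithium (E)-4-methoxybuta-1,3-dien-2-olate | C=C(O[Li])/C=C/OC
F7 | step 4 | (E)-1-[2,5-bis(benzyloxy)phenyl]-5-methoxypent-4-ene-1,3-dione | CO/C=C/C(=O)CC(=O)c1cc(OCc2ccccc2)ccc1OCc1ccccc1
F8 | step 4 | 2-[2,5-bis(benzyloxy)phenyl]-4H-pyran-4-one | O=c1ccoc(-c2cc(OCc3ccccc3)ccc2OCc2ccccc2)c1
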